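## The problem

Compound 18 is a pentabrominated diaryl ether. Ring A (C1 OMe, C2 Br, C3 H, C4 Br, C5 Br, C6 O) is joined through the C6 oxygen to C1' of ring B (C2' H, C3' Br, C4' H, C5' Br, C6' OH). No ring has to be closed and there is no stereocentre, so configuration is not an issue.

The central bond O–C1' links two crowded, electron-poor partners: the ring A oxygen sits between OMe and Br, and C1' sits beside the C6' oxygen. A metal-catalysed etherification would also have to pick one carbon–halogen bond out of many.

Each ring is a catechol derivative whose two oxygens must be told apart (OMe against O-aryl on ring A, O-aryl against free OH on ring B). On ring A, the bromines at C2 and C4 are ortho and para to the C1 oxygen, but C5–Br is meta to it, and C3, para to the ether oxygen, stays free. The oxygen that directs bromination therefore has to be chosen deliberately.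

The five aryl C–Br bonds rule out hydrogenolysis, unselective halogen–metal exchange and hot copper or palladium chemistry. Any aryl anion next to bromine can lose bromide to give an aryne.

The enabling feature lies in ring B: its oxygens sit on the adjacent carbons C1' and C6', C5' beside C6' carries bromine, and C2' beside C1' carries hydrogen. A C1'–C6' aryne is thus flanked by a withdrawing group on one side only, which polarises it for O–C1' formation and leaves C6' to accept a second group.

## Retrosynthesis

**18 to 15.** The C6'–O bond of target 18 is traced back to a C6'–I bond in 1,2,5-tribromo-3-(3,5-dibromo-2-iodophenoxy)-4-methoxybenzene 15.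
- C6' cannot carry a protected oxygen through an aryne step in which it is one of the aryne carbons.
- No oxygen electrophile is known to intercept an aryl anion in the presence of a phenolate, whereas iodine donors do.
- Iodine is the one halogen that magnesium can address beside five bromines.
- The forward reaction must exchange only at iodine, keep the ortho-bromo Grignard reagent 16 cold enough not to lose bromide, and oxidise the boronate 17 without protodeboronation.

**15 to 10, 5 and 11.** Cutting O–C1' and C6'–I together gives the ring A phenol 10, the silylaryl triflate 5 and nonafluoro-1-iodobutane 11. In the forward sense these react through phenolate 12, 3,5-dibromobenzyne 13 and the aryl anion 14.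
- An Ullmann coupling would have to join a di-ortho-substituted, weakly nucleophilic phenolate to a polyhalogenated partner and discriminate between halogens on both rings.
- An SNAr route needs an activating group at C6' that must later become OH; it is kept in reserve.
- The aryne needs no transition metal, leaves C–Br bonds alone and takes the hindered phenolate without complaint.
- The cut gives two monocyclic pieces of similar size, each already carrying all its bromines.
- The forward step must add the oxygen at C1' only and must iodinate C6' faster than the anion is protonated or loses bromide.

**5 to 2 to 1.** The C–Si and O–S bonds of 5 are cut back to the silyl ether 2 of 2,4,6-tribromophenol 1, by way of aryllithium 3 and lithium phenolate 4. Because 1 is symmetrical, both ortho bromines are equivalent, and the only selectivity required is ortho over para exchange. The sequence is silylation, bromine–lithium exchange with O-to-C silyl migration, and triflation.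

**10 to 8 to 7 to 6.** The C6–O bond of 10 is derived from a formyl group by Baeyer–Villiger oxidation of aldehyde 8 through formate 9. The O–CH3 bond is cut to salicylaldehyde 7, and the C2–Br and C4–Br bonds are cut to 2-bromo-6-hydroxybenzaldehyde 6.
- In 6 the free hydroxyl (the later methoxy oxygen) directs bromine to exactly C2 and C4.
- The C5 bromine is already present in 6.
- The formyl carbon marks C6, so the two ring A oxygens are never free at the same time and no selective methylation of a catechol is needed.
- Brominating a salicylaldehyde is more dependable than formylating a deactivated tribrominated phenol next to bromine, which is why the formyl group is bought and not introduced.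

## Roads not taken

**Alternative 1:** ring A is cut at C1–C2 and C5–C6.
- Forward step: 2,5-dibromothiophene 1,1-dioxide A2 serves as an electron-poor diene towards the bis(tert-butyldimethylsilyl) ketene acetal A3 of the ring B aryloxyacetic acid. Cycloaddition, loss of sulfur dioxide and elimination of silanol would give the silyl ether A1. A1 holds both ring A oxygens and the bromines at C2 and C5.
- Merits: the diene is symmetrical, so there is no regiochemical question. The missing C4 bromine lies para to the C1 hydroxyl once the silyl group is off.
- Weak points: A2 is a labile diene that dimerises readily. A3 is a hindered alkene with three oxygen substituents. Ring B must carry a benzyl group that cannot be removed by hydrogenolysis beside aryl bromides, so a Lewis acid has to distinguish benzyl from methyl ether at the end. Four operations follow the key step (desilylation, bromination, methylation, debenzylation), against one in the chosen plan.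
- Comparison: this road never generates an aryl anion beside bromine and has no aryne regiochemistry to control, which makes it safer on that count. The chosen plan offers convergence, no protecting group, and all five bromines fixed in the building blocks before the rings are joined.

**Alternative 2:** ring B is cut at C5'–C6' and C4'–C5', a one-carbon insertion.
- Forward step: dibromocarbene from bromoform and KOtBu adds to the silyl enol ether double bond of the cyclopentadiene A5. The dibromocyclopropane opens with loss of bromide and of the silyl group, and the six-membered ring aromatises to the bromophenol A4. Bromination para to the new hydroxyl then installs C3'–Br.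
- Merits: C5'–Br and the free C6'–OH arrive together without a protecting group. The endgame is a single electrophilic substitution with no organometallic step on a polybromide. In those respects it is better than the chosen plan.
- Weak points: A5 is a 2,3-dioxygenated cyclopentadiene whose double bonds migrate by 1,5-hydrogen shifts and which dimerises. Making it requires attaching the hindered ring A phenolate to a cyclopentane-1,2-dione equivalent. The carbene must choose the silyl enol ether over the aryl enol ether double bond. The final bromination must spare C3–H of ring A, which is para to the ether oxygen.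
- Comparison: the chosen plan uses stable arene building blocks made by standard reactions and a regiochemistry fixed by one bromine. It pays for this with a two-stage iodide-to-phenol conversion.

**Alternative 3:** ring A is derived from cyclohexane-1,3-dione, and its aromaticity and two C–Br bonds are created last.
- Forward step: the bromoenone A7 is treated with three equivalents of Br2. Alpha-bromination and loss of HBr give the phenol, which is brominated ortho and para to the new hydroxyl to give A6. Methylation and debenzylation finish the synthesis.
- Merits: every step is classical and the materials are cheap. The awkward C5 bromine starts as the vinyl bromide, and the other two follow the natural directing effect of the phenol. In terms of precedent this road is at least as good as the chosen one.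
- Weak points: A7 requires a C–O bond between C2 of the dione and a ring B phenol, then conversion of one carbonyl into a vinyl bromide. The aromatisation exposes the benzyl ether and the activated ring B to excess bromine and HBr. The benzyl group again has to be removed by a Lewis acid that spares the methyl ether. The sequence is linear and of similar length.
- Comparison: the chosen plan is convergent and protecting-group-free, and never exposes the assembled ether to bromine. In exchange it rests on a key step whose nucleophile class is untested.

Key step: step 6

Remark: 18 is achiral and the diaryl ether is taken as freely rotating, so no configuration has to be set; 1, 6 and 11 are taken as purchased.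

**Step 1**
Reactants: 1 2,4,6-tribromophenol
Product: 2 (2,4,6-tribromophenoxy)trimethylsilane
Conditions: HMDS (0.7 equiv), THF, reflux; volatiles removed, crude used directly
Reagents that add atoms: hexamethyldisilazane, C[Si](C)(C)N[Si](C)(C)C
Why: O-silylation of an acidic phenol by a silazane with loss of ammonia; the trimethylsilyl ether is the standard entry to ortho-silylaryl triflates.

**Step 2**
Reactants: 2 (2,4,6-tribromophenoxy)trimethylsilane
Product: 5 2,4-dibromo-6-(trimethylsilyl)phenyl trifluoromethanesulfonate, via ortho-lithiated silyl ether 3 (not isolated), via lithium phenolate 4 (not isolated)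
Conditions: n-BuLi (1.05 equiv), THF, −100 → −78 °C; then Tf2O, −78 → 0 °C
Reagents that add atoms: trifluoromethanesulfonic anhydride, O=S(=O)(OS(=O)(=O)C(F)(F)F)C(F)(F)F
Why: Bromine–lithium exchange occurs at one of the two equivalent ortho bromines, favoured over the para bromine by the inductive and coordinating silyloxy group. The aryllithium undergoes a retro-Brook O-to-C silyl shift and the phenolate is O-sulfonylated; the sequence is established for ortho-bromophenols, including 2,6-dibromophenol.

**Step 3**
Reactants: 6 2-bromo-6-hydroxybenzaldehyde
Product: 7 3,5,6-tribromo-2-hydroxybenzaldehyde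
Conditions: Br2 (2.2 equiv), AcOH, rt → 50 °C
Reagents that add atoms: bromine, BrBr
Why: Electrophilic aromatic bromination; the hydroxyl directs to its ortho and para positions, and the meta-directing formyl group and the existing bromine point to the same two carbons, so no other isomer is expected.

**Step 4**
Reactants: 7 3,5,6-tribromo-2-hydroxybenzaldehyde
Product: 8 2,3,5-tribromo-6-methoxybenzaldehyde
Conditions: MeI (1.5 equiv), K2CO3, DMF, rt
Reagents that add atoms: iodomethane, CI
Why: Williamson O-methylation of an acidic, fully ionised salicylaldehyde; there is no second hydroxyl to compete.

**Step 5**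
Reactants: 8 2,3,5-tribromo-6-methoxybenzaldehyde
Product: 10 2,3,5-tribromo-6-methoxyphenol, via aryl formate 9 (not isolated)
Conditions: mCPBA (2 equiv), CH2Cl2, rt → reflux; then MeOH, Et3N (cat.), rt
Reagents that add atoms: 3-chloroperoxybenzoic acid, OOC(=O)c1cccc(Cl)c1
Why: Baeyer–Villiger oxidation of an ortho-alkoxybenzaldehyde; the ortho methoxy donor and the out-of-plane twist of the di-ortho-substituted formyl group favour aryl over hydride migration, and the activated aryl formate is cleaved by mild methanolysis.

**Step 6**
Reactants: 10 2,3,5-tribromo-6-methoxyphenol; 5 2,4-dibromo-6-(trimethylsilyl)phenyl trifluoromethanesulfonate; 11 nonafluoro-1-iodobutane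
Product: 15 1,2,5-tribromo-3-(3,5-dibromo-2-iodophenoxy)-4-methoxybenzene, via potassium phenolate 12 (not isolated), via 3,5-dibromobenzyne 13 (not isolated), via arylpotassium 14 (not isolated)
Conditions: KH (1.05 equiv), THF, 0 °C; then 11 (10 equiv), KF (2 equiv), 18-crown-6 (2 equiv), slow addition of 5 (1.5 equiv), THF, −20 °C → rt, dark, slow argon sweep
Reagents that add atoms: none
Why: Proposed new method: fluoride from KF/18-crown-6 attacks silicon of 5 and triflate departs to give 3,5-dibromobenzyne 13; the preformed phenolate 12 adds to it and the aryl anion 14 abstracts iodine from 11 in a halophilic substitution, so that O–C1' and C6'–I form in one operation. The closest known reaction types are the fluoride-induced O-arylation of phenols with ortho-silylaryl triflates and the three-component aryne couplings in which a sulfur or nitrogen anion adds and the ortho carbanion takes a halogen from a polyhalogenated carbon donor; an aryloxide has not been used in that role. No ring closes and no stereocentre is formed. Regioselectivity of addition is required and is supplied by the single flanking C5'–Br bond: its inductive pull distorts the aryne so that C1' is the flatter, more electrophilic terminus and the charge develops at C6' beside bromine, and the bulk of the di-ortho-substituted phenolate further disfavours attack at the carbon next to bromine. The second demand is chemoselectivity at the anion: iodine transfer must outrun protonation and loss of the neighbouring bromide. This is addressed by a proton-free medium (phenolate from KH, THF in place of acetonitrile), a tenfold excess of 11 that can pre-associate with the phenolate oxygen through a halogen bond and so lies beside C6' as the charge appears, and slow addition of 5 at low temperature. The perfluorobutyl anion left behind collapses to octafluorobutene and fluoride, which makes the iodine transfer irreversible and returns the desilylating agent; the argon sweep removes the volatile fluoroalkene.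

**Step 7**
Reactants: 15 1,2,5-tribromo-3-(3,5-dibromo-2-iodophenoxy)-4-methoxybenzene
Product: 18 2,4-dibromo-6-(2,3,5-tribromo-6-methoxyphenoxy)phenol, via arylmagnesium chloride 16 (not isolated), via dimethyl arylboronate 17 (not isolated)
Conditions: iPrMgCl·LiCl (1.05 equiv), THF, −78 °C; B(OMe)3, −78 → 0 °C; then AcOH, 30% aq H2O2, 0 °C → rt
Reagents that add atoms: hydrogen peroxide, OO
Why: Iodine–magnesium exchange is far faster than bromine–magnesium exchange at −78 °C, and more so for an iodide flanked by oxygen and bromine; the ortho-bromo Grignard reagent is stable at that temperature. Borylation followed by peroxide oxidation under acidic conditions (1,2-shift of aryl from boron to oxygen) gives the phenol while limiting base-promoted protodeboronation.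

## Compound list

1 | 2,4,6-tribromophenol | Oc1c(Br)cc(Br)cc1Br | starting material
2 | (2,4,6-tribromophenoxy)trimethylsilane | C[Si](C)(C)Oc1c(Br)cc(Br)cc1Br | intermediate
3 | [3,5-dibromo-2-(trimethylsilyloxy)phenyl]lithium | C[Si](C)(C)Oc1c([Li])cc(Br)cc1Br | intermediate
4 | lithium 2,4-dibromo-6-(trimethylsilyl)phenolate | C[Si](C)(C)c1cc(Br)cc(Br)c1[O-].[Li+] | intermediate
5 | 2,4-dibromo-6-(trimethylsilyl)phenyl trifluoromethanesulfonate | C[Si](C)(C)c1cc(Br)cc(Br)c1OS(=O)(=O)C(F)(F)F | intermediate
6 | 2-bromo-6-hydroxybenzaldehyde | O=Cc1c(O)cccc1Br | starting material
7 | 3,5,6-tribromo-2-hydroxybenzaldehyde | O=Cc1c(O)c(Br)cc(Br)c1Br | intermediate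
8 | 2,3,5-tribromo-6-methoxybenzaldehyde | COc1c(Br)cc(Br)c(Br)c1C=O | intermediate
9 | 2,3,5-tribromo-6-methoxyphenyl formate | COc1c(Br)cc(Br)c(Br)c1OC=O | intermediate
10 | 2,3,5-tribromo-6-methoxyphenol | COc1c(Br)cc(Br)c(Br)c1O | intermediate
11 | nonafluoro-1-iodobutane | FC(F)(F)C(F)(F)C(F)(F)C(F)(F)I | starting material
12 | potassium 2,3,5-tribromo-6-methoxyphenolate | COc1c(Br)cc(Br)c(Br)c1[O-].[K+] | intermediate
13 | 3,5-dibromobenzyne (3,5-dibromo-1,2-didehydrobenzene) | BrC1=CC(Br)=CC#C1 | intermediate
14 | [2,4-dibromo-6-(2,3,5-tribromo-6-methoxyphenoxy)phenyl]potassium | COc1c(Br)cc(Br)c(Br)c1Oc1cc(Br)cc(Br)c1[K] | intermediate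
15 | 1,2,5-tribromo-3-(3,5-dibromo-2-iodophenoxy)-4-methoxybenzene | COc1c(Br)cc(Br)c(Br)c1Oc1cc(Br)cc(Br)c1I | intermediate
16 | [2,4-dibromo-6-(2,3,5-tribromo-6-methoxyphenoxy)phenyl]magnesium chloride | COc1c(Br)cc(Br)c(Br)c1Oc1cc(Br)cc(Br)c1[Mg]Cl | intermediate
17 | dimethyl [2,4-dibromo-6-(2,3,5-tribromo-6-methoxyphenoxy)phenyl]boronate | COc1c(Br)cc(Br)c(Br)c1Oc1cc(Br)cc(Br)c1B(OC)OC | intermediate
18 | 2,4-dibromo-6-(2,3,5-tribromo-6-methoxyphenoxy)phenol | COc1c(Br)cc(Br)c(Br)c1Oc1cc(Br)cc(Br)c1O | target

## Step count and risks

Total step count: 7. Longest linear sequence: 5 steps (6 → 7 → 8 → 10 → 15 → 18; steps 3, 4, 5, 6, 7). The aryne precursor branch (steps 1 and 2) joins at step 6.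

**Step 6 (key step, proposed new method).**
- What may go wrong: the carbanion at C6' expels the neighbouring bromide before it is iodinated, which opens a second aryne and leads to over-arylation. Protonation of that anion by adventitious acid would give the iodine-free ether. The phenolate may also be consumed by the electrophilic fluoroalkene that the spent iodine donor releases.
- Fallback, by known chemistry: it sets out from 10 and returns at 18, bypassing 15 and step 7. Nucleophilic aromatic substitution of 10 on purchased 2,4-dibromo-6-fluorobenzaldehyde (O=Cc1c(F)cc(Br)cc1Br; K2CO3, DMAc, heat), in which the ortho formyl group activates displacement of fluoride, should give 2,4-dibromo-6-(2,3,5-tribromo-6-methoxyphenoxy)benzaldehyde F1. Baeyer–Villiger oxidation with mCPBA would give 2,4-dibromo-6-(2,3,5-tribromo-6-methoxyphenoxy)phenyl formate F2, and methanolysis of F2 gives 18.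

**Step 7.**
- What may go wrong: protodeboronation of the di-ortho-substituted, electron-poor boronate during oxidation, which returns a C6'–H ether. Loss of magnesium halide from the ortho-bromo Grignard reagent on premature warming is also possible.
- Fallback: it sets out from 15 and returns at 18. After the same exchange at −78 °C, the arylmagnesium species is oxygenated directly with tert-butyl peroxybenzoate, so that no boron intermediate is involved. This should give 1,2,5-tribromo-3-(3,5-dibromo-2-tert-butoxyphenoxy)-4-methoxybenzene F3, and trifluoroacetic acid in CH2Cl2 then cleaves the tert-butyl ether to 18.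

**Step 5.**
- What may go wrong: hydride migrates in place of the electron-poor aryl group in the peracid adduct, which leads to the benzoic acid. Peracid addition to the hindered carbonyl may also be slow.
- Fallback: it sets out from 8 and returns at 10; the competing hydride is replaced by a methyl group, which migrates far less readily than aryl. MeMgBr (THF, −78 °C) should give racemic 1-(2,3,5-tribromo-6-methoxyphenyl)ethanol F4. Dess–Martin periodinane would oxidise it to 1-(2,3,5-tribromo-6-methoxyphenyl)ethanone F5. Baeyer–Villiger oxidation with trifluoroperacetic acid would give 2,3,5-tribromo-6-methoxyphenyl acetate F6, and methanolysis (K2CO3, MeOH) gives 10.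

**Step 2.**
- What may go wrong: exchange at the para bromine, attack of n-BuLi at silicon, or incomplete migration of silicon from oxygen to carbon, each giving inseparable silyl isomers or desilylated phenol.
- Fallback: it sets out from 1 and returns at 5; the intramolecular silyl shift is replaced by external silylation of a chelated aryllithium. MOMCl with iPr2NEt should give 1,3,5-tribromo-2-(methoxymethoxy)benzene F7. Ortho exchange with n-BuLi at −78 °C, guided by the acetal oxygens, and quenching with Me3SiCl would give [3,5-dibromo-2-(methoxymethoxy)phenyl]trimethylsilane F8. HCl in MeOH would release 2,4-dibromo-6-(trimethylsilyl)phenol F9, and Tf2O with pyridine converts F9 into 5.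

## Further compounds

F1 | step 6 | 2,4-dibromo-6-(2,3,5-tribromo-6-methoxyphenoxy)benzaldehyde | COc1c(Br)cc(Br)c(Br)c1Oc1cc(Br)cc(Br)c1C=O
F2 | step 6 | 2,4-dibromo-6-(2,3,5-tribromo-6-methoxyphenoxy)phenyl formate | COc1c(Br)cc(Br)c(Br)c1Oc1cc(Br)cc(Br)c1OC=O
F3 | step 7 | 1,2,5-tribromo-3-(3,5-dibromo-2-tert-butoxyphenoxy)-4-methoxybenzene | COc1c(Br)cc(Br)c(Br)c1Oc1cc(Br)cc(Br)c1OC(C)(C)C
F4 | step 5 | racemic 1-(2,3,5-tribromo-6-methoxyphenyl)ethanol | COc1c(Br)cc(Br)c(Br)c1C(C)O
F5 | step 5 | 1-(2,3,5-tribromo-6-methoxyphenyl)ethanone | COc1c(Br)cc(Br)c(Br)c1C(C)=O
F6 | step 5 | 2,3,5-tribromo-6-methoxyphenyl acetate | COc1c(Br)cc(Br)c(Br)c1OC(C)=O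
F7 | step 2 | 1,3,5-tribromo-2-(methoxymethoxy)benzene | COCOc1c(Br)cc(Br)cc1Br
F8 | step 2 | [3,5-dibromo-2-(methoxymethoxy)phenyl]trimethylsilane | COCOc1c(Br)cc(Br)cc1[Si](C)(C)C
F9 | step 2 | 2,4-dibromo-6-(trimethylsilyl)phenol | C[Si](C)(C)c1cc(Br)cc(Br)c1O
A1 | alternative 1 | tert-butyl{2-[2-(benzyloxy)-3,5-dibromophenoxy]-3,6-dibromophenoxy}dimethylsilane | CC(C)(C)[Si](C)(C)Oc1c(Br)ccc(Br)c1Oc1cc(Br)cc(Br)c1OCc1ccccc1
A2 | alternative 1 | 2,5-dibromothiophene 1,1-dioxide | O=S1(=O)C(Br)=CC=C1Br
A3 | alternative 1 | bis(tert-butyldimethylsilyl) ketene acetal of [2-(benzyloxy)-3,5-dibromophenoxy]acetic acid | CC(C)(C)[Si](C)(C)OC(O[Si](C)(C)C(C)(C)C)=COc1cc(Br)cc(Br)c1OCc1ccccc1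
A4 | alternative 2 | 2-bromo-6-(2,3,5-tribromo-6-methoxyphenoxy)phenol | COc1c(Br)cc(Br)c(Br)c1Oc1cccc(Br)c1O
A5 | alternative 2 | tert-butyldimethyl{[3-(2,3,5-tribromo-6-methoxyphenoxy)cyclopenta-1,3-dien-2-yl]oxy}silane | COc1c(Br)cc(Br)c(Br)c1OC1=CCC=C1O[Si](C)(C)C(C)(C)C
A6 | alternative 3 | 2-[2-(benzyloxy)-3,5-dibromophenoxy]-3,4,6-tribromophenol | Oc1c(Br)cc(Br)c(Br)c1Oc1cc(Br)cc(Br)c1OCc1ccccc1
A7 | alternative 3 | 2-[2-(benzyloxy)-3,5-dibromophenoxy]-3-bromocyclohex-2-en-1-one | O=C1CCCC(Br)=C1Oc1cc(Br)cc(Br)c1OCc1ccccc1
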